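I began with blue.

| flask | X | J | remark | time |
|---|---|---|---|---|
| amber | 0.017 M | 0.0675 M | run made earlier |  |
| blue | 0.20 M | 0.0675 M | run made earlier |  |
| grey | 0.075 M | 0.042 M | run made earlier |  |
| noon | 0.30 M | 0.0200 M |  | 2.0 min |
| dusk | 0.075 M | 0.0675 M |  | 2.0 min |
| autumn | 0.050 M | 0.0150 M |  | 2.0 min |
| summer | 0.020 M | 0.0150 M |  | 2.0 min |
| midnight | 0.15 M | 0.150 M |  | 2.0 min |

| run | time / s | Z / % | X / % |
|---|---|---|---|
| amber | 10.0 | 24.0 | 46.6 |
| amber | 30.0 | 43.1 | 15.4 |
| amber | 60.0 | 44.5 | 6.7 |
| amber | 80.0 | 41.2 | 2.8 |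
| amber | 120 | 36.4 | 3.1 |
| blue | 25.0 | 26.1 | 67.4 |
| blue | 50.0 | 21.9 | 67.2 |
| blue | 80.0 | 18.8 | 67.9 |
| blue | 90.0 | 16.0 | 67.4 |
| blue | 120 | 14.6 | 66.3 |
| grey | 10.0 | 23.2 | 74.3 |
| grey | 30.0 | 35.7 | 58.0 |
| grey | 60.0 | 36.8 | 51.6 |
| grey | 80.0 | 33.0 | 51.7 |
| grey | 120 | 30.6 | 48.6 |

(scatter of a reading: 1 percentage point)

- the flasks put in order of amount of Z, in percent of the X charged, best first, at 2.0 min (noon / dusk / autumn / summer / midnight)
- the same order at 8.0 min (noon / dusk / autumn / summer / midnight)
- the amount of Z, in percent of the X charged of the flask you put first, at 2.0 min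
- the amount of Z, in percent of the X charged of the flask you put last, at 2.0 min



In blue, X read 67.4% at 25.0 s and 66.3% at 120 s. I froze it there. The X lost, 0.0652 M, matched the 0.0675 M of J charged, so J was blue's limiting reagent. Z kept falling, however. Read as first-order, blue's Z fell at 0.00611 s⁻¹.

My doubt was that amber's late readings gave 0.00335 s⁻¹, slower than blue. A first-order constant should not change like that. So I supposed that Z is lost by meeting a partner born with it, and that the two fall together. The reciprocal of Z's molarity should then rise in a straight line. I called its slope the pairing constant and read it from blue as 0.159 M⁻¹ s⁻¹, a second-order loss. It reckoned blue's Z at 50.0 s as 21.6%, and the reading was 21.9%.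

So I took the reciprocal of the Z made, added the constant times the time, and inverted. With grey's J as the Z made, this gave 31.1% at 120 s, against a reading of 30.6%. Amber objected: the rule gave 75.5% and the reading was 36.4%. Amber had far more J per X than any asked flask, so I kept the rule for those flasks and set amber aside.

A second objection was that Z is not made at once. Amber's fall in X gave 0.820 M⁻¹ s⁻¹ for the making step. The making time, one over this constant and the J charged, was 81.3 s in summer and 18.1 s in dusk, and I counted neither as short against 2.0 min. So I corrected summer, dusk, autumn, midnight and noon alike. Second-order making gave as Z made 0.0108 M in summer, 0.0618 M in dusk, 0.0147 M in autumn, 0.140 M in midnight and 0.0200 M in noon.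

At 2.0 min I reckoned summer 44.7%, dusk 37.8%, midnight 25.5%, autumn 22.9% and noon 4.83%. At 8.0 min, with the charged J as the Z made, autumn, at 14.0%, passed midnight, at 8.04%. The forecast differed from this: it gave midnight > dusk > summer > autumn > noon and then midnight > dusk > summer > autumn > noon, with 53% and 2.2%, holding that “Z then decays roughly first-order”.

The flasks gave summer > dusk > midnight > autumn > noon and then summer > dusk > autumn > midnight > noon, with 43.3% and 4.82%.

    Q + Z → E (k = 0.162 M⁻¹ s⁻¹)
    L + J ⇌ Q + D (K = 1.50, k = 0.209 M⁻¹ s⁻¹)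
    X + J ⇌ Q + Z (K = 7.70, k = 1.30 M⁻¹ s⁻¹)
    Z + J ⇌ Q + L (K = 0.360, k = 11.5 M⁻¹ s⁻¹)

Midnight held 25.5% at 2.0 min, below summer's 43.3%. Noon, reckoned at 4.83%, stood at 4.82%. Its neighbour kept noon's 0.0200 M of J but had X lowered to 0.075 M, which is 0.267 equiv of J to X. With the same second-order making and the same pairing constant, I reckoned 19.3%. At 2.0 min that neighbour had 2.8% of its J left and held 19.3% of Z.

The runs were computed for an exercise.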